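**Strategy.** Daucane numbering: ring A is the cyclopentane C1–C5 (C1 quaternary, C4 isopropyl carbinol, C5 ring-fusion CH); ring B is the cycloheptene; C6 bears the ester. The plan rests on the hindered C1–C5 bond and exploits the aldol-type array O–C4–C5–C6–O beside C1. Ring A is grown from a cyclobutanol (C1–C4) whose carbinol carbon C4 carries a trans-oxirane (C5–C6). One Lewis-acid semipinacol shift moves C1 from C4 to C5: it enlarges the ring, forms C1–C5 with inversion at C5, keeps C6–O and unveils the C4 ketone. C1 comes from a catalytic asymmetric allylic alkylation; isopropyl addition, ring-closing metathesis of ring B and acylation complete the route.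

Key step: step 9

Assumption: the ligand antipode named in step 4 is assigned by analogy with related substrates; the mirror-image ligand would be used if the opposite sense of induction were found.

Step 1
Reactants: 1 cyclopentane-1,3-dione
Product: 2 2-diazocyclopentane-1,3-dione
Conditions: 4-acetamidobenzenesulfonyl azide, Et3N, MeCN, 0 °C to rt
Reagents that add atoms: 4-acetamidobenzenesulfonyl azide, CC(=O)Nc1ccc(cc1)S(=O)(=O)N=[N+]=[N-]
Why: Regitz diazo transfer to the doubly activated methylene group of a 1,3-dione is a standard reaction and creates no stereocentre.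

Step 2
Reactants: 2 2-diazocyclopentane-1,3-dione; 3 allyl alcohol
Product: 5 allyl 2-oxocyclobutane-1-carboxylate, via acylketene 4 (not isolated)
Conditions: toluene, 160–180 °C, sealed vessel (microwave)
Reagents that add atoms: none
Why: Thermal Wolff rearrangement of the cyclic 2-diazo-1,3-dione contracts the ring to acylketene 4, which allyl alcohol traps as the β-keto ester, and the new stereocentre is configurationally labile and left undefined.

Step 3
Reactants: 5 allyl 2-oxocyclobutane-1-carboxylate
Product: 6 allyl 1-methyl-2-oxocyclobutane-1-carboxylate (racemic)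
Conditions: MeI, K2CO3, acetone, rt
Reagents that add atoms: iodomethane, CI
Why: C-alkylation of the soft β-keto ester enolate gives the racemic quaternary ester, whose configuration is erased in the next step.

Step 4
Reactants: 6 allyl 1-methyl-2-oxocyclobutane-1-carboxylate
Product: 7 (R)-2-allyl-2-methylcyclobutan-1-one
Conditions: Pd2(dba)3 (2.5 mol %), (R)-(CF3)3-t-BuPHOX (6 mol %), toluene, 20 °C
Reagents that add atoms: none
Why: In this decarboxylative asymmetric allylic alkylation (Tsuji–Trost type) zerovalent palladium ionises the allyl ester, carbon dioxide is lost and the prochiral enolate recombines with the allyl unit inside the chiral PHOX–palladium complex, which sets C1 as R from both enantiomers of 6.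

Step 5
Reactants: 8 ethynylmagnesium bromide; 9 3-chloro-2-methylprop-1-ene
Product: 10 2-methylpent-1-en-4-yne
Conditions: CuCl (5 mol %), THF, 0 to 50 °C; distilled as a THF solution
Reagents that add atoms: none
Why: Copper-catalysed allylic substitution of an alkynyl Grignard reagent on methallyl chloride is the standard entry to skipped 1,4-enynes, direct and allylic attack give the same product, and no stereocentre is formed.

Step 6
Reactants: 10 2-methylpent-1-en-4-yne
Product: 12 (E)-1-iodo-4-methylpenta-1,4-diene, via alkenylzirconocene chloride 11 (not isolated)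
Conditions: Cp2ZrHCl, THF, rt; then I2, 0 °C
Reagents that add atoms: iodine, II; zirconocene chloride hydride Cp2ZrHCl, [H][Zr](Cl)(C1C=CC=C1)C1C=CC=C1 (its Zr, Cl and Cp atoms stay only in 11)
Why: Hydrozirconation adds Zr–H syn and terminally to the alkyne much faster than to the 1,1-disubstituted alkene, and iodinolysis with retention fixes the E geometry that later becomes the trans-oxirane.

Step 7
Reactants: 12 (E)-1-iodo-4-methylpenta-1,4-diene; 7 (R)-2-allyl-2-methylcyclobutan-1-one
Product: 14 (1S,2R)-2-allyl-2-methyl-1-[(1E)-4-methylpenta-1,4-dien-1-yl]cyclobutan-1-ol, via alkenyllithium 13 (not isolated)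
Conditions: 12, t-BuLi (2 equiv), Et2O, −78 °C; then 7, −78 °C; H2O
Reagents that add atoms: tert-butyllithium, [Li]C(C)(C)C (its lithium stays only in 13)
Why: Iodine–lithium exchange with retention of geometry and 1,2-addition to the strained, electrophilic cyclobutanone give the tertiary allylic alcohol, attack anti to the larger allyl group should favour the (1S) epimer, and because this carbon becomes the ketone carbon in step 9 the minor epimer is carried along.

Step 8
Reactants: 14 (1S,2R)-2-allyl-2-methyl-1-[(1E)-4-methylpenta-1,4-dien-1-yl]cyclobutan-1-ol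
Product: 15 (1R,2R)-2-allyl-2-methyl-1-[(2R,3S)-3-(2-methylprop-2-en-1-yl)oxiran-2-yl]cyclobutan-1-ol
Conditions: Hf(OtBu)4 (10 mol %), BHA (C2-symmetric bishydroxamic acid from trans-cyclohexane-1,2-diamine, 11 mol %, enantiomer giving the (2R,3S)-oxirane), cumene hydroperoxide, MgO, toluene, 0 °C
Reagents that add atoms: cumene hydroperoxide, CC(C)(OO)c1ccccc1
Why: In this hydroxyl-directed catalytic asymmetric epoxidation of a tertiary allylic alcohol only the alkene allylic to the hafnium alkoxide is oxidised, so the vinyl and methallyl groups survive, syn oxygen transfer to the E-alkene gives the trans-oxirane, and the chiral ligand chooses the face that makes C5 R and C6 S for either carbinol epimer.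

Step 9
Reactants: 15 (1R,2R)-2-allyl-2-methyl-1-[(2R,3S)-3-(2-methylprop-2-en-1-yl)oxiran-2-yl]cyclobutan-1-ol
Product: 16 (2S,3R)-3-allyl-2-[(1S)-1-hydroxy-3-methylbut-3-en-1-yl]-3-methylcyclopentan-1-one
Conditions: BF3·OEt2 (20 mol %), CH2Cl2, −78 to −40 °C; aq NaHCO3
Reagents that add atoms: none
Why: BF3 binds the oxirane oxygen, and as the C5–O bond next to carbinol carbon C4 lengthens, the antiperiplanar ring bond C4–C1 shifts to C5 while the C4 hydroxyl oxygen becomes the ketone, which is the semipinacol rearrangement of a 2,3-epoxy alcohol, well known for 1-oxiranylcyclobutanols. No ring is closed by cyclisation: ring A arises by a 1,2-shift that enlarges the cyclobutane C1–C2–C3–C4 to the cyclopentanone C1–C2–C3–C4–C5, driven by release of cyclobutane strain. C5 is set by inversion because C1 enters anti to the departing oxygen, C6 keeps the oxirane configuration and becomes the free carbinol, and C1 migrates with retention, so the trans-oxirane becomes the (5S,6S) aldol with its side chain cis to the C1 methyl group and trans to the allyl group. The step needs migration of C1 and not of C3; the quaternary carbon carries the developing positive charge better than the methylene carbon, and free rotation about C4–C5 lets either carbinol epimer reach the reactive conformer, so both converge on 16. It also needs cleavage at C5 and not at C6, which is secured because only C5 is flanked by the electron-releasing carbinol carbon, and the low temperature and substoichiometric acid protect the aldol from dehydration and retro-aldol cleavage.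

Step 10
Reactants: 16 (2S,3R)-3-allyl-2-[(1S)-1-hydroxy-3-methylbut-3-en-1-yl]-3-methylcyclopentan-1-one; 17 isopropylmagnesium chloride
Product: 18 (1R,2S,3R)-3-allyl-2-[(1S)-1-hydroxy-3-methylbut-3-en-1-yl]-3-methyl-1-(propan-2-yl)cyclopentan-1-ol
Conditions: LaCl3·2LiCl (1.1 equiv), THF, rt; then 17 (3 equiv), −40 to 0 °C; aq NH4Cl
Reagents that add atoms: none
Why: Lanthanum-mediated Grignard 1,2-addition suppresses enolisation and β-hydride reduction, and within the chelate of the C6 alkoxide and the C4 carbonyl the isopropyl group attacks the face opposite the C5 side chain and the pseudoaxial C1 methyl group, which sets C4 with its hydroxyl cis to both.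

Step 11
Reactants: 18 (1R,2S,3R)-3-allyl-2-[(1S)-1-hydroxy-3-methylbut-3-en-1-yl]-3-methyl-1-(propan-2-yl)cyclopentan-1-ol
Product: 19 jaeschkeanadiol, (3R,3aS,4S,8aR)-6,8a-dimethyl-3-(propan-2-yl)-1,2,3a,4,5,8-hexahydroazulene-3,4-diol
Conditions: second-generation Hoveyda–Grubbs catalyst (5 mol %), CH2Cl2 (high dilution), 40 °C
Reagents that add atoms: none
Why: Ring-closing metathesis of the vinyl and the 1,1-disubstituted alkene on trans-disposed neighbouring carbons closes the seven-membered ring B with its endocyclic trisubstituted C8=C9 alkene, tolerates the free diol and touches no stereocentre.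

Step 12
Reactants: 19 jaeschkeanadiol; 20 4-acetoxybenzoic acid
Product: 22 ferutinine, via O-acetylferutinine 21 (not isolated)
Conditions: 20, DCC, DMAP, CH2Cl2, rt; then pyrrolidine, rt
Reagents that add atoms: none
Why: Steglich esterification acylates the secondary C6 hydroxyl and leaves the tertiary C4 hydroxyl untouched, and aminolysis then cleaves the activated aryl acetate far faster than the hindered secondary alkyl benzoate.

**Compound list**
1 | cyclopentane-1,3-dione | O=C1CCC(=O)C1 | starting material
2 | 2-diazocyclopentane-1,3-dione | [N-]=[N+]=C1C(=O)CCC1=O | intermediate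
3 | allyl alcohol | C=CCO | starting material
4 | 2-(oxomethylidene)cyclobutan-1-one (acylketene) | O=C=C1CCC1=O | intermediate
5 | allyl 2-oxocyclobutane-1-carboxylate (labile stereocentre, undefined) | C=CCOC(=O)C1CCC1=O | intermediate
6 | allyl 1-methyl-2-oxocyclobutane-1-carboxylate (racemic) | C=CCOC(=O)C1(C)CCC1=O | intermediate
7 | (R)-2-allyl-2-methylcyclobutan-1-one | C=CC[C@@]1(C)CCC1=O | intermediate
8 | ethynylmagnesium bromide | C#C[Mg]Br | starting material
9 | 3-chloro-2-methylprop-1-ene | C=C(C)CCl | starting material
10 | 2-methylpent-1-en-4-yne | C=C(C)CC#C | intermediate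
11 | chloro[(1E)-4-methylpenta-1,4-dien-1-yl]zirconocene | Cl[Zr](/C=C/CC(C)=C)(C1C=CC=C1)C1C=CC=C1 | intermediate
12 | (E)-1-iodo-4-methylpenta-1,4-diene | I/C=C/CC(C)=C | intermediate
13 | (1E)-4-methylpenta-1,4-dien-1-yllithium | [Li]/C=C/CC(C)=C | intermediate
14 | (1S,2R)-2-allyl-2-methyl-1-[(1E)-4-methylpenta-1,4-dien-1-yl]cyclobutan-1-ol (dienyl chain cis to methyl) | C=CC[C@@]1(C)CC[C@]1(O)/C=C/CC(C)=C | intermediate
15 | (1R,2R)-2-allyl-2-methyl-1-[(2R,3S)-3-(2-methylprop-2-en-1-yl)oxiran-2-yl]cyclobutan-1-ol (trans-oxirane) | C=CC[C@@]1(C)CC[C@]1(O)[C@@H]2O[C@H]2CC(C)=C | intermediate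
16 | (2S,3R)-3-allyl-2-[(1S)-1-hydroxy-3-methylbut-3-en-1-yl]-3-methylcyclopentan-1-one (side chain cis to methyl) | C=CC[C@@]1(C)CCC(=O)[C@@H]1[C@@H](O)CC(C)=C | intermediate
17 | isopropylmagnesium chloride | CC(C)[Mg]Cl | starting material
18 | (1R,2S,3R)-3-allyl-2-[(1S)-1-hydroxy-3-methylbut-3-en-1-yl]-3-methyl-1-(propan-2-yl)cyclopentan-1-ol | C=CC[C@@]1(C)CC[C@@](O)(C(C)C)[C@@H]1[C@@H](O)CC(C)=C | intermediate
19 | jaeschkeanadiol (trans-fused) | CC1=CC[C@@]2(C)CC[C@@](O)(C(C)C)[C@@H]2[C@@H](O)C1 | intermediate
20 | 4-acetoxybenzoic acid | CC(=O)Oc1ccc(cc1)C(=O)O | starting material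
21 | O-acetylferutinine (jaeschkeanadiol 6-(4-acetoxybenzoate)) | CC1=CC[C@@]2(C)CC[C@@](O)(C(C)C)[C@@H]2[C@@H](OC(=O)c2ccc(OC(C)=O)cc2)C1 | intermediate
22 | ferutinine | CC1=CC[C@@]2(C)CC[C@@](O)(C(C)C)[C@@H]2[C@@H](OC(=O)c2ccc(O)cc2)C1 | target

**Total step count:** 12. **Longest linear sequence:** 10 steps (steps 1–4 and 7–12, from cyclopentane-1,3-dione).

**Steps most likely to fail**

Step 9.
- What may go wrong: the methylene carbon C3 may migrate in place of C1, a hydride may shift within the activated oxirane, or the aldol may lose water or cleave by retro-aldol reaction under the Lewis acid.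
- The fallback sets out from 7 and 10 and comes back at 16. It keeps the four- to five-membered ring enlargement but triggers it with a π-acid.
- Enyne 10 is deprotonated with n-BuLi to lithium acetylide F1, which adds to 7 to give alkynylcyclobutanol F2. The carbinol configuration of F2 is irrelevant.
- (Ph3P)AuCl/AgSbF6 in CH2Cl2 activates the alkyne, and C1 attacks it anti to gold. This gives (E)-alkylidenecyclopentanone F3. The more substituted ring carbon is the known migrating group in this reaction type.
- Copper-catalysed conjugate borylation follows (CuCl, NaOtBu, a chiral Josiphos-type bisphosphine, B2pin2, MeOH, THF). It places boron on C6 under ligand control, and protonation puts the side chain trans to the allyl group, giving β-boryl ketone F4.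
- NaBO3·4H2O oxidises the C–B bond with retention to 16.

Step 8.
- What may go wrong: facial selectivity may be poor for the mismatched carbinol epimer, the remote alkenes may be oxidised in competition, or the oxirane may open early and unselectively on the Lewis-acidic metal.
- The fallback sets out from 14 and comes back at 16. It sets C6 first and relays it to C5.
- Pyridinium chlorochromate (C5H5NH[CrO3Cl]) in CH2Cl2 effects the Babler–Dauben oxidative transposition to cyclobutylidene enone F5.
- CBS reduction ((R)-methyl oxazaborolidine, catecholborane, −78 °C) gives (S)-allylic alcohol F6.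
- Hydroxyl-directed epoxidation (VO(acac)2, t-BuOOH) gives oxaspirohexane F7. Allylic 1,3-strain with the ring methylene cis to C6 fixes the reactive conformer.
- Et2AlCl then induces the analogous shift of C1 from C4 to C5 with inversion at C5. The oxirane oxygen becomes the ketone oxygen of 16.

Step 10.
- What may go wrong: the hindered ketone may enolise, the metal aldolate may cleave by retro-aldol reaction, or the isopropyl reagent may transfer a β-hydride instead of adding.
- The fallback sets out from 16 and comes back at 19. It changes both the order of events and the nucleophile.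
- Ring-closing metathesis of 16 (second-generation Hoveyda–Grubbs catalyst, CH2Cl2, 40 °C) gives bicyclic hydroxy ketone F8.
- Isopropenylmagnesium bromide with CeCl3 (THF, −78 °C) cannot act as a hydride donor. It adds from the face opposite the angular methyl group to give isopropenyl diol F9.
- Hydrogenation with RhCl(PPh3)3 and H2 (1 atm, benzene) saturates only the 1,1-disubstituted alkene and leaves the trisubstituted ring alkene, giving 19.

**Further compounds**
F1 | step 9 | lithium 4-methylpent-4-en-1-yn-1-ide | [Li]C#CCC(C)=C
F2 | step 9 | (1R,2R)-2-allyl-2-methyl-1-(4-methylpent-4-en-1-yn-1-yl)cyclobutan-1-ol | C=CC[C@@]1(C)CC[C@]1(O)C#CCC(C)=C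
F3 | step 9 | (3R,2E)-3-allyl-3-methyl-2-(3-methylbut-3-en-1-ylidene)cyclopentan-1-one | C=CC[C@@]1(C)CCC(=O)/C1=C/CC(C)=C
F4 | step 9 | C6-pinacolboryl analogue of 16 (boron in place of the C6 hydroxyl, same spatial arrangement) | C=CC[C@@]1(C)CCC(=O)[C@@H]1[C@@H](B2OC(C)(C)C(C)(C)O2)CC(C)=C
F5 | step 8 | (1E)-1-[(2R)-2-allyl-2-methylcyclobutylidene]-4-methylpent-4-en-2-one | C=CC[C@@]1(C)CC/C1=C\C(=O)CC(C)=C
F6 | step 8 | (2S,1E)-1-[(2R)-2-allyl-2-methylcyclobutylidene]-4-methylpent-4-en-2-ol | C=CC[C@@]1(C)CC/C1=C\[C@@H](O)CC(C)=C
F7 | step 8 | (1S)-1-[4-allyl-4-methyl-1-oxaspiro[2.3]hexan-2-yl]-3-methylbut-3-en-1-ol (oxirane oxygen on the face of the C6 hydroxyl) | C=CC[C@@]1(C)CC[C@@]12O[C@@H]2[C@@H](O)CC(C)=C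
F8 | step 10 | (3aS,4S,8aR)-4-hydroxy-6,8a-dimethyl-1,2,3a,4,5,8-hexahydroazulen-3-one | CC1=CC[C@@]2(C)CCC(=O)[C@@H]2[C@@H](O)C1
F9 | step 10 | 3-isopropenyl analogue of jaeschkeanadiol | CC1=CC[C@@]2(C)CC[C@@](O)(C(C)=C)[C@@H]2[C@@H](O)C1
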